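In a one-step world each catalyst turns over at one pace at a given substrate charge, so the opening rate per catalyst charged is the same in the oak and ash runs, whose substrate charges are equal.

| flask | substrate | free catalyst | time |
|---|---|---|---|
| oak | 0.100 M | 0.0100 M |  |
| ash | 0.100 M | 0.0150 M |  |
| maple | 0.0500 M | 0.0100 M | 8.1 h |

- oak run (time / h: [target] / M): 0.36: 0.0028; 1.1: 0.0104; 2.1: 0.0187; 3.3: 0.0279; 4.7: 0.0384; 6.3: 0.0472; 8.1: 0.0566
- ash run (time / h: [target] / M): 0.36: 0.0082; 1.1: 0.0247; 2.1: 0.0429; 3.3: 0.0605; 4.7: 0.0759; 6.3: 0.0859; 8.1: 0.0929

(standard deviation of a reading: 3 × 10⁻⁴ M)

- how the opening rate goes with [free catalyst] round the charge of the oak run: the exponent of the rate at two percent of substrate gone to target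
- target in the maple run at 8.1 h, as a share of the substrate charged

- Overall: substrate -> target, with free catalyst as catalyst.
- Constant volume, constant temperature.
- A reading of a species includes what of it is bound.
- An order is taken over about fifteen percent of the charge, up and down.

1. Count turnovers at nearly equal early target: the oak run has turned 18.7% of its substrate at 2.1 h, the ash run 24.7% at 1.1 h. Over those stretches the oak run gives 0.890 /h per catalyst and the ash run 1.50 /h, faster. The one-step picture fails.

2. A better estimate lets pace grow with catalyst, so that rate goes as its square. Ash holds 1.50 times the catalyst of oak, which gives a rate ratio of 2.25. The readings give 2.52, higher, a gap of 0.272.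

3. That gap might be scatter. But the scatter of the two readings moves the ratio by about 0.0711, less than the gap, so the gap stays.

4. Suppose an equal amount of catalyst does no work in the oak and ash runs, and rate goes as the square of what works. Then the root of the rate ratio, 1.59, equals working catalyst in ash over working catalyst in oak. That gives 15.0% for the dead share, the fraction of the oak catalyst charge lost before any turnover.

5. Small changes in charge weigh more on what works, so the order round the oak charge is twice the charge over the working part: 2.35. The objection is that a plain power law reads 2.28 from the same ratio, lower. But that is a chord from oak to ash, and the order asked is the slope at the oak charge. Both come from one ratio, so neither checks the other.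

6. The forecast says order 2.4 and 70% for maple, slightly above this reckoning on the order, and adds that "substrate mildly holds catalyst back".

The flask gives order 2.4 and 67.4%.

    free catalyst + substrate ⇌ catalyst-substrate complex, settled at all times (3.820 /M)
    catalyst-substrate complex + free catalyst → target + 2 free catalyst (687.6 /M/h)
    free catalyst + impurity → spent catalyst
    catalyst-substrate complex → spent catalyst + substrate (0.06336 /h)

The impurity makes the dead share: oak without its step shows order 2.0, which is what the rule gives at a dead share of zero. In maple, restoring the dead share raises pace 1.38 times. If substrate falls by a fixed fraction per hour, the 32.6% left is raised to that power, which puts target at 78.7%. Maple without that step gives 80.5%.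

The readings are calculated on assumed constants, and the scatter is random.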